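**Retrosynthetic overview** (oxolane numbering of the target: O1, C2 aryl, C3 CH2O-ester, C4 benzyl, C5)
1. Agastinol 13 is disconnected at the ester into (2R,3S,4S)-lariciresinol 11 and 4-hydroxybenzoic acid 12 (Mitsunobu, last step).
2. 11 comes from the twofold-symmetric furofuran 9 by hydrogenolysis, which removes both O-benzyl groups and opens the temporary oxolane at one benzylic C–O bond.
3. 9 comes from the acyclic epoxy cinnamyl ether 6 in one operation (Cp2TiCl, then I2): bond C3–C4 by radical 5-exo closure (temporary oxolane, formed first), then bond O1–C2 by alkoxide attack on a benzylic iodide (oxolane of the target, formed second).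
4. Enabling feature of 6: the oxirane (O1, C5, C4) hangs by its CH carbon C4 on a benzylic carbon whose ether oxygen carries the cinnamyl chain. C4 is thus five atoms from the styrene β-carbon C3, and O1 five atoms from the benzylic carbon C2. The single benzylic stereocentre (Sharpless kinetic resolution) controls C4, C3 and C2.
5. 6 comes from epoxy alcohol 4 and cinnamyl bromide 5 (Williamson), both made from one racemic allylic alcohol 3 (O-benzylvanillin 1 plus vinylmagnesium bromide 2).

Key step: step 5

Remark: the target is (2R,3S,4S) with C2/C3 trans and C3/C4 cis; this is the relative configuration of lariciresinol, and the route is planned for that enantiomer.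

**Step 1**
Reactants: 1 4-(benzyloxy)-3-methoxybenzaldehyde; 2 vinylmagnesium bromide
Product: 3 rac-1-[4-(benzyloxy)-3-methoxyphenyl]prop-2-en-1-ol
Conditions: THF, −78 to 0 °C; then H2O/sat. aq. NH4Cl
Reagents that add atoms: none
Why: Grignard 1,2-addition of a vinyl nucleophile to an aromatic aldehyde should give the allylic alcohol as a racemate, which is what step 2 (resolution) and step 3 (loss of the stereocentre) both need.

**Step 2**
Reactants: 3 rac-1-[4-(benzyloxy)-3-methoxyphenyl]prop-2-en-1-ol
Product: 4 (S)-[4-(benzyloxy)-3-methoxyphenyl][(2R)-oxiran-2-yl]methanol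
Conditions: Ti(OiPr)4 (0.15 equiv), L-(+)-diisopropyl tartrate (0.2 equiv), tBuOOH (0.45 equiv), 4 Å MS, CH2Cl2, −20 °C, stopped near 45% conversion; chromatography separates 4 from unreacted (S)-enriched 3
Reagents that add atoms: tert-butyl hydroperoxide, CC(C)(C)OO
Why: Sharpless asymmetric epoxidation run as a kinetic resolution of a secondary allylic alcohol: with L-(+)-tartrate the (R)-enantiomer of 3 should be epoxidised much faster and erythro-selectively, which fixes the benzylic carbinol stereocentre of 4 (S by the priority rules) under reagent control and leaves (S)-enriched 3 for step 3.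

**Step 3**
Reactants: 3 rac-1-[4-(benzyloxy)-3-methoxyphenyl]prop-2-en-1-ol (the (S)-enriched material recovered from step 2)
Product: 5 1-(benzyloxy)-4-[(1E)-3-bromoprop-1-en-1-yl]-2-methoxybenzene
Conditions: PBr3 (0.4 equiv), Et2O, 0 °C, 30 min; used crude at once
Reagents that add atoms: phosphorus tribromide, BrP(Br)Br
Why: Bromination of a 1-arylallyl alcohol with allylic transposition (SN2'-type collapse to the conjugated isomer) should give the (E)-cinnamyl bromide, and because the stereocentre is lost the slow-reacting enantiomer recovered from step 2 is used here.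

**Step 4**
Reactants: 4 (S)-[4-(benzyloxy)-3-methoxyphenyl][(2R)-oxiran-2-yl]methanol; 5 1-(benzyloxy)-4-[(1E)-3-bromoprop-1-en-1-yl]-2-methoxybenzene
Product: 6 (2R)-2-[(S)-[4-(benzyloxy)-3-methoxyphenyl]{[(2E)-3-[4-(benzyloxy)-3-methoxyphenyl]prop-2-en-1-yl]oxy}methyl]oxirane
Conditions: NaH (1.2 equiv), Bu4NI (0.1 equiv), 5 (1.3 equiv), THF, 0 °C to rt
Reagents that add atoms: none
Why: Williamson ether synthesis (SN2 of the sodium alkoxide of 4 on the primary allylic bromide), the standard O-alkylation of Sharpless epoxy alcohols under aprotic conditions where Payne rearrangement is slow, should join the two halves through the temporary ether oxygen without touching either stereocentre.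

**Step 5**
Reactants: 6 (2R)-2-[(S)-[4-(benzyloxy)-3-methoxyphenyl]{[(2E)-3-[4-(benzyloxy)-3-methoxyphenyl]prop-2-en-1-yl]oxy}methyl]oxirane
Product: 9 (1R,3aS,4R,6aS)-1,4-bis[4-(benzyloxy)-3-methoxyphenyl]tetrahydro-1H,3H-furo[3,4-c]furan, via benzylic organotitanium 7 (not isolated), via benzylic iodide 8 (not isolated)
Conditions: Cp2TiCl2 (2.5 equiv), Zn dust, THF, rt (green Cp2TiCl solution, decanted from Zn), added dropwise to 6 in THF, rt; then I2 (1.5 equiv), rt to 45 °C; aq. Na2S2O3; recrystallisation
Reagents that add atoms: none
Why: Cp2TiCl (trivalent titanium) opens the oxirane by single-electron transfer at the C–O bond of its CH carbon, which leaves O1 on C5 as a titanium alkoxide and a secondary radical at C4 that closes 5-exo-trig onto the styrene β-carbon (bond C3–C4, temporary oxolane); the benzylic radical is captured by a second Cp2TiCl to give 7, iodine converts the C–Ti bond into benzylic iodide 8, and the titanium alkoxide displaces iodide 5-exo-tet (bond O1–C2, oxolane of the target). The closest known reaction type is the Nugent–RajanBabu epoxide-opening radical cyclisation of epoxy cinnamyl ethers ended by iodine-induced cycloetherification, established for racemic 2,6-diaryl furofurans. C4 and C3 are set in the radical closure by the benzylic stereocentre from step 2 through a Beckwith–Houk chair-like transition state: its aryl group sits pseudo-equatorial, so the CH2O–Ti arm on C4 ends trans to it, while that arm and the new benzylic arm on C3 end cis, which is the cis ring fusion. The oxirane CH becomes planar in the radical, so its configuration in 6 is irrelevant and both epoxide epimers would converge. C2 is set in the second closure, where the aryl group takes the convex face of the forming cis-fused bicycle and the configurationally labile benzylic iodide lets both epimers funnel to the diequatorial, twofold-symmetric product, whose crystallisation should also raise the enantiomeric purity. The step needs cyclisation to outrun reduction of the first radical by a second Cp2TiCl (which would deoxygenate the epoxide); the fast addition to a styrene and the slow addition of the reagent secure this, and homolysis toward the secondary rather than the primary radical is the normal regiochemistry.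

**Step 6**
Reactants: 9 (1R,3aS,4R,6aS)-1,4-bis[4-(benzyloxy)-3-methoxyphenyl]tetrahydro-1H,3H-furo[3,4-c]furan
Product: 11 4-[(2R,3S,4S)-4-(4-hydroxy-3-methoxybenzyl)-3-(hydroxymethyl)oxolan-2-yl]-2-methoxyphenol, via debenzylated furofuran 10 (not isolated)
Conditions: H2 (1 atm), 10% Pd/C, EtOAc–MeOH 1:1, rt, followed by HPLC and stopped when 10 is consumed
Reagents that add atoms: none
Why: Pd-catalysed hydrogenolysis should first remove the two aryl benzyl ethers (10) and then cut one benzylic C–O bond of the strained bicycle, the reduction known for 2,6-diaryl furofurans; the two benzylic C–O bonds of 10 are exchanged by the twofold axis, so opening the temporary ring gives one oxolane only, C2, C3 and C4 are not involved, and the monocyclic product should react more slowly, which allows the reaction to be stopped.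

**Step 7**
Reactants: 11 4-[(2R,3S,4S)-4-(4-hydroxy-3-methoxybenzyl)-3-(hydroxymethyl)oxolan-2-yl]-2-methoxyphenol; 12 4-hydroxybenzoic acid
Product: 13 agastinol [(2R,3S,4S)-2-(4-hydroxy-3-methoxyphenyl)-4-(4-hydroxy-3-methoxybenzyl)oxolan-3-yl]methyl 4-hydroxybenzoate
Conditions: PPh3 (1.3 equiv), DIAD (1.3 equiv), 12 (1.5 equiv), THF, 0 °C to rt
Reagents that add atoms: none
Why: Mitsunobu esterification: only the primary alcohol of 11 can form the alkoxyphosphonium ion and the carboxylic acid of 12 is by far the most acidic pronucleophile, so the ester should form in the presence of the three free phenols (as in Mitsunobu esterifications of unprotected phenolic acids) with no stereocentre involved.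

**Compound list**
1 | 4-(benzyloxy)-3-methoxybenzaldehyde (O-benzylvanillin) | O=Cc1ccc(OCc2ccccc2)c(OC)c1 | starting material
2 | vinylmagnesium bromide | C=C[Mg]Br | starting material
3 | rac-1-[4-(benzyloxy)-3-methoxyphenyl]prop-2-en-1-ol | COc1cc(ccc1OCc1ccccc1)C(O)C=C | intermediate
4 | (S)-[4-(benzyloxy)-3-methoxyphenyl][(2R)-oxiran-2-yl]methanol | COc1cc(ccc1OCc1ccccc1)[C@H](O)[C@H]1CO1 | intermediate
5 | 1-(benzyloxy)-4-[(1E)-3-bromoprop-1-en-1-yl]-2-methoxybenzene | COc1cc(/C=C/CBr)ccc1OCc1ccccc1 | intermediate
6 | (2R)-2-[(S)-[4-(benzyloxy)-3-methoxyphenyl]{[(2E)-3-[4-(benzyloxy)-3-methoxyphenyl]prop-2-en-1-yl]oxy}methyl]oxirane | COc1cc(ccc1OCc1ccccc1)[C@H](OC/C=C/c1ccc(OCc2ccccc2)c(OC)c1)[C@H]1CO1 | intermediate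
7 | benzylic organotitanium species after radical cyclisation (not isolated): 2-aryl oxolane, 2,3-trans-3,4-cis, with CH2O–TiCp2Cl on C3 and CH(aryl)–TiCp2Cl on C4, titanium-bearing carbon of undefined configuration | COc1cc(ccc1OCc1ccccc1)[C@@H]1OC[C@H]([C@H]1CO[Ti](Cl)(C1C=CC=C1)C1C=CC=C1)C(c1ccc(OCc2ccccc2)c(OC)c1)[Ti](Cl)(C1C=CC=C1)C1C=CC=C1 | intermediate
8 | benzylic iodide with titanium alkoxide (not isolated): same oxolane with CH2O–TiCp2Cl on C3 and CH(I)(aryl) on C4 | COc1cc(ccc1OCc1ccccc1)[C@@H]1OC[C@H]([C@H]1CO[Ti](Cl)(C1C=CC=C1)C1C=CC=C1)C(I)c1ccc(OCc2ccccc2)c(OC)c1 | intermediate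
9 | (1R,3aS,4R,6aS)-1,4-bis[4-(benzyloxy)-3-methoxyphenyl]tetrahydro-1H,3H-furo[3,4-c]furan (di-O-benzyl ether of the pinoresinol enantiomer with R aryl carbons) | COc1cc(ccc1OCc1ccccc1)[C@@H]1OC[C@@H]2[C@H]1CO[C@H]2c1ccc(OCc2ccccc2)c(OC)c1 | intermediate
10 | (1R,3aS,4R,6aS)-pinoresinol, 4,4'-(tetrahydro-1H,3H-furo[3,4-c]furan-1,4-diyl)bis(2-methoxyphenol) (not isolated) | COc1cc(ccc1O)[C@@H]1OC[C@@H]2[C@H]1CO[C@H]2c1ccc(O)c(OC)c1 | intermediate
11 | 4-[(2R,3S,4S)-4-(4-hydroxy-3-methoxybenzyl)-3-(hydroxymethyl)oxolan-2-yl]-2-methoxyphenol ((2R,3S,4S)-lariciresinol) | COc1cc(C[C@@H]2CO[C@@H](c3ccc(O)c(OC)c3)[C@@H]2CO)ccc1O | intermediate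
12 | 4-hydroxybenzoic acid | OC(=O)c1ccc(O)cc1 | starting material
13 | agastinol, [(2R,3S,4S)-2-(4-hydroxy-3-methoxyphenyl)-4-(4-hydroxy-3-methoxybenzyl)oxolan-3-yl]methyl 4-hydroxybenzoate | COc1cc(C[C@@H]2CO[C@@H](c3ccc(O)c(OC)c3)[C@@H]2COC(=O)c2ccc(O)cc2)ccc1O | target

**Summary**
Total step count: 7. Longest linear sequence: 6 steps (steps 1, 2, 4, 5, 6, 7 from compound 1; the branch through step 3 is equally long).

Three steps most likely to fail:

Step 5. The iodine-triggered second ring closure may not be clean: loss of HI from the benzylic iodide, or closure with the aryl group on the concave face, would erode the yield and the configuration at C2. Fallback: starting from 6, the same radical cyclisation is ended with dilute aqueous acid instead of iodine (Cp2TiCl, THF, rt; then aq. NaH2PO4). This protonates the benzylic carbon–titanium bond and should give the monocyclic oxolane 4,4'-di-O-benzyl-(2R,3S,4S)-lariciresinol F1. In F1 the oxolane kept is the one closed by the radical step, and its benzylic ether is the one made in step 4. Brief hydrogenolysis of the two aryl benzyl ethers (H2, 10% Pd/C, EtOAc) returns to the route at 11.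

Step 6. Over-reduction: the second benzylic C–O bond may also be hydrogenolysed if the two cleavage rates lie too close together, which opens the remaining oxolane to the 1,4-diol. Fallback: the two events are separated. Starting from 9, hydrogenolysis is stopped after debenzylation (H2, 10% Pd/C, EtOAc, short contact) and 10 is isolated. 10 is then opened by ionic hydrogenation (Et3SiH, CF3CO2H or BF3·OEt2, CH2Cl2, −78 to −40 °C). The strained bicyclic benzylic ether should ionise more readily than the monocyclic product, and the cation is trapped by hydride, which returns to the route at 11. No new compound is made.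

Step 7. Competing O-alkylation of a phenol (of 11 or of 12) by the alkoxyphosphonium ion would give aryl ethers and oligomers. Fallback: starting from 11, all three hydroxyls are silylated (TBSCl, imidazole, DMF) to the tris-O-(tert-butyldimethylsilyl) ether of 11 F2. The primary alkyl silyl ether is then removed selectively with mild acid (PPTS, MeOH, rt) to give 4,4'-bis-O-(tert-butyldimethylsilyl)-(2R,3S,4S)-lariciresinol F3. Carbodiimide esterification with 4-[(tert-butyldimethylsilyl)oxy]benzoic acid (EDC·HCl, DMAP, CH2Cl2) gives tris-O-(tert-butyldimethylsilyl)agastinol F4. Buffered fluoride (TBAF, AcOH, THF, 0 °C) removes the three aryl silyl ethers and returns to the route at 13.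

**Further compounds**
F1 | step 5 | 4,4'-di-O-benzyl-(2R,3S,4S)-lariciresinol, {(2R,3S,4S)-2-[4-(benzyloxy)-3-methoxyphenyl]-4-[4-(benzyloxy)-3-methoxybenzyl]oxolan-3-yl}methanol | COc1cc(C[C@@H]2CO[C@@H](c3ccc(OCc4ccccc4)c(OC)c3)[C@@H]2CO)ccc1OCc1ccccc1
F0 | step 6 | none | none
F2 | step 7 | tris-O-(tert-butyldimethylsilyl) ether of 11 (two aryl silyl ethers, one primary alkyl silyl ether) | COc1cc(C[C@@H]2CO[C@@H](c3ccc(O[Si](C)(C)C(C)(C)C)c(OC)c3)[C@@H]2CO[Si](C)(C)C(C)(C)C)ccc1O[Si](C)(C)C(C)(C)C
F3 | step 7 | 4,4'-bis-O-(tert-butyldimethylsilyl)-(2R,3S,4S)-lariciresinol (primary alcohol free) | COc1cc(C[C@@H]2CO[C@@H](c3ccc(O[Si](C)(C)C(C)(C)C)c(OC)c3)[C@@H]2CO)ccc1O[Si](C)(C)C(C)(C)C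
F4 | step 7 | tris-O-(tert-butyldimethylsilyl)agastinol | COc1cc(C[C@@H]2CO[C@@H](c3ccc(O[Si](C)(C)C(C)(C)C)c(OC)c3)[C@@H]2COC(=O)c2ccc(O[Si](C)(C)C(C)(C)C)cc2)ccc1O[Si](C)(C)C(C)(C)C
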